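Amounts first. Per litre of the first phase the flask holds 2.0 M of substrate and 1.40 M of reagent in the second phase. The reagent is the limiting reagent, with less charged than substrate, and target in the flask can reach at most 70.0% of the substrate charged. The south run held 1 M of substrate against 1.4 M of reagent.

| flask | substrate | reagent in the second phase | remark | time | volume of the second phase over the first |
|---|---|---|---|---|---|
| south | 1 M | 1.4 M | run made earlier |  |  |
| flask | 2.0 M | 1.40 M |  | 15 min | 2.0 |

south run (percent of the substrate charged)

| time / min | target / % | substrate / % |
|---|---|---|
| 1.00 | 2.2 | 98.2 |
| 1.50 | 1.1 | 99.0 |
| 2.50 | 2.6 | 98.4 |
| 4.00 | 2.5 | 99.0 |
| 8.00 | 7.4 | 92.5 |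
| 12.0 | 9.8 | 92.2 |

(each reading ± 1 percentage point)

- in the second phase: reagent in the second phase; everything else is in the first
- charges count per volume of the first phase; a concentration in a rate is the amount of a species over the volume of its own phase; every rate counts per litre of the first phase
- the numbers in the tables scatter by 1 percentage point (one standard deviation)
- what may be going on: substrate + reagent in the reaction phase -> target; reagent in the reaction phase <-> reagent in the second phase
- the earlier runs hold the two phases in the same ratio of volumes as the flask asked about

- target at 15 min, in percent of the substrate charged
- the change that raises the amount of target at 15 min, in percent of the substrate charged most ("none" if none brings more than 2 percentage points) (alpha / eta / none)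
- amount of target at 15 min, in percent of the substrate charged, after eta

- alpha: doubling the transfer coefficient of the reagent in the second phase, all else as stated
- eta: doubling the amount of reagent in the second phase, all else as stated

Here is our own reckoning, in slow motion. In the first instants reagent crosses into the reaction phase. The south readings show no delay above their scatter of 1 percentage point, so we assume the crossing keeps up, though one substrate level cannot test this.

In the middle, the last south reading gives 9.8% at 12.0 min, a reading of 0.00817 min⁻¹. This is the fractional rate, the share of charged substrate becoming target per minute, a pseudo-first-order constant. It follows [reagent in the reaction phase], not [substrate], and the flask has the south reagent charge and phase ratio. So the flask starts at the same fractional rate, which gives 12.3% at 15 min.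

Towards the end the rate drifts. That much target spends 17.5% of the flask's reagent charge, so the fractional rate sags by about 8.75% on average, and we expect 11.2%. Doubling the reagent doubles the fractional rate and holds the spent share, giving 22.4%. Doubling transfer adds little on our assumption.

The forecast, holding that “One run at one substrate level cannot separate these”, gives 9%, below our estimate. It chooses eta and expects 17.5% after it.

The flask gives 10.7%. The best change is eta, which adds 9.6 points and reaches 20.2%, while alpha adds 0.13 points.

    substrate + reagent in the reaction phase → target (k = 4.40 × 10⁻⁴ L mol⁻¹ s⁻¹)
    reagent in the reaction phase ⇌ reagent in the second phase, rate k2*([reagent in the reaction phase] - [reagent in the second phase]/K2) per volume of the first phase (partition coefficient = 1.70, kL = 0.0480 s⁻¹)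

Target in the flask shifts by 5 points when reagent in the second phase alone goes to 0.725 M or 2.11 M, or when time alone goes to 7.58 min or 23.5 min. In the flask, [reagent in the reaction phase] sinks from 0.309 M at 1.50 min to 0.267 M at 15.0 min, and the mean fractional rate is 0.00713 min⁻¹, below the south reading. At 1.2 M of substrate, the south fractional rate with a spent share of 10.5% gives 11.7%, and that neighbour stands at 11.0%.

All runs were computed from invented constants; the scatter is artificial.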